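**Retrosynthetic overview**
1. Feature: in ring C, C2–C3–C4 is a 1,3-dioxygenated three-carbon unit (C4=O towards ring A, C2–O1 on the ring B side), and its middle carbon C3 is tied back to O–C2' of ring B through C9H2–C10H2–C11(CH3)2. The unit is therefore carried as an isoxazole (C2=N, O–C4) fused to the eight-membered oxocine.
2. Ring C is opened at O1–C2 (phenol addition–elimination on an enaminone), and the enaminone is traced back to the isoxazole by N–O hydrogenolysis.
3. Key disconnection: C2–C3 and O–C4 together, by intramolecular cycloaddition of a ring B nitrile oxide (C2) onto the tethered ring A aryl alkyne (C3≡C4).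
4. The oxime precursor is cut at C2'–O (SNAr of a tertiary alkoxide on a 2-fluorobenzonitrile), at C4–ring A (Sonogashira, run before the SNAr so that no terminal acetylide competes with the alkoxide) and at C11–CH3 (Grignard).
5. Ring order: rings A and B are bought; isoxazole and oxocine close together in step 8; the pyranone ring C closes in step 10.

Key step: step 8

Remark: flavone numbering is used (O1, C2, C3, C4 in ring C; C9, C10, C11 in the tether; primed atoms in ring B). Compound 8 is taken as a catalogue compound.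

**Step 1**
Reactants: 1 5-methoxyresorcinol
Product: 2 1-methoxy-3,5-bis(methoxymethoxy)benzene
Conditions: MeOCH2Cl (2.5 equiv.), i-Pr2NEt (3 equiv.), CH2Cl2, 0 °C → rt
Reagents that add atoms: chloromethyl methyl ether, COCCl
Why: Williamson-type O-alkylation of both phenols by the reactive α-chloro ether under amine base should give the bis-acetal, which withstands the later bases and hydrides and directs the metalation of step 2.

**Step 2**
Reactants: 2 1-methoxy-3,5-bis(methoxymethoxy)benzene
Product: 4 2-iodo-5-methoxy-1,3-bis(methoxymethoxy)benzene, via aryllithium 3 (not isolated)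
Conditions: n-BuLi (1.1 equiv.), THF, 0 °C, 1 h; then I2, −78 °C → rt
Reagents that add atoms: iodine, II
Why: Directed ortho-metalation should remove the C–H flanked by the two OCH2OCH3 groups, because both acetal oxygens chelate lithium there and OCH2OCH3 directs more strongly than OCH3, and iodinolysis of the aryllithium then fixes iodine at that carbon.

**Step 3**
Reactants: 5 ethyl pent-4-ynoate
Product: 6 2-methylhex-5-yn-2-ol
Conditions: MeMgBr (3.3 equiv.), THF, 0 °C → rt; then aq. NH4Cl
Reagents that add atoms: methylmagnesium bromide, C[Mg]Br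
Why: Double Grignard addition to the ester (one further equivalent is consumed by the acetylenic C–H, which is restored on work-up) should give the tertiary carbinol that becomes C11 with its two methyl groups.

**Step 4**
Reactants: 4 2-iodo-5-methoxy-1,3-bis(methoxymethoxy)benzene; 6 2-methylhex-5-yn-2-ol
Product: 7 6-[4-methoxy-2,6-bis(methoxymethoxy)phenyl]-2-methylhex-5-yn-2-ol
Conditions: PdCl2(PPh3)2 (5 mol %), CuI (10 mol %), Et3N/DMF 1:1, 70 °C, degassed
Reagents that add atoms: none
Why: In this Sonogashira coupling the weak C–I bond should add oxidatively to zerovalent palladium (formed in the flask from the divalent precatalyst) despite the two flanking acetal oxygens, the slim copper acetylide transmetalates without steric penalty, and the free tertiary hydroxyl is tolerated.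

**Step 5**
Reactants: 7 6-[4-methoxy-2,6-bis(methoxymethoxy)phenyl]-2-methylhex-5-yn-2-ol; 8 4-(benzyloxy)-2-fluorobenzonitrile
Product: 10 4-(benzyloxy)-2-{[6-(4-methoxy-2,6-bis(methoxymethoxy)phenyl)-2-methylhex-5-yn-2-yl]oxy}benzonitrile, via potassium alkoxide 9 (not isolated)
Conditions: KN(SiMe3)2 (1.1 equiv.), THF, 0 °C, 20 min; then 8, 0 → 50 °C
Reagents that add atoms: none
Why: In this SNAr (addition–elimination) the pre-formed potassium tertiary alkoxide should attack the fluorine-bearing carbon, since the ortho cyano group stabilises the Meisenheimer anion, the benzyloxy group is meta to the site of attack and does not oppose it, and pre-forming the alkoxide keeps the silylamide from attacking the fluoride itself.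

**Step 6**
Reactants: 10 4-(benzyloxy)-2-{[6-(4-methoxy-2,6-bis(methoxymethoxy)phenyl)-2-methylhex-5-yn-2-yl]oxy}benzonitrile
Product: 12 4-(benzyloxy)-2-{[6-(4-methoxy-2,6-bis(methoxymethoxy)phenyl)-2-methylhex-5-yn-2-yl]oxy}benzaldehyde, via N-aluminio aldimine 11 (not isolated)
Conditions: i-Bu2AlH (1.5 equiv.), CH2Cl2, −78 → −20 °C; then 10% aq. AcOH, 0 °C
Reagents that add atoms: water, O
Why: Partial hydride reduction of the nitrile should stop at the N-aluminated aldimine, which cold dilute acetic acid hydrolyses to the aldehyde without touching the internal alkyne, the benzyl ether, the acetals or the tertiary aryl ether.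

**Step 7**
Reactants: 12 4-(benzyloxy)-2-{[6-(4-methoxy-2,6-bis(methoxymethoxy)phenyl)-2-methylhex-5-yn-2-yl]oxy}benzaldehyde
Product: 13 (E)-4-(benzyloxy)-2-{[6-(4-methoxy-2,6-bis(methoxymethoxy)phenyl)-2-methylhex-5-yn-2-yl]oxy}benzaldehyde oxime
Conditions: NH2OH·HCl (1.5 equiv.), NaOAc (2 equiv.), EtOH/H2O, rt
Reagents that add atoms: hydroxylamine hydrochloride, Cl.NO
Why: Buffered oxime condensation of the aryl aldehyde should give the thermodynamically preferred (E)-aldoxime (OH anti to the aryl group), and either oxime isomer would lead to the same nitrile oxide.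

**Step 8**
Reactants: 13 (E)-4-(benzyloxy)-2-{[6-(4-methoxy-2,6-bis(methoxymethoxy)phenyl)-2-methylhex-5-yn-2-yl]oxy}benzaldehyde oxime
Product: 15 5-[4-methoxy-2,6-bis(methoxymethoxy)phenyl]isoxazole whose C3 carries ring B (4'-benzyloxy) and whose C4 is joined through CH2CH2C(CH3)2–O to C2' of that ring (isoxazole-fused dimethyl-dihydrobenzoxocine), via nitrile oxide 14 (not isolated)
Conditions: PhI(OAc)2 (1.2 equiv., syringe pump, 10 h), ClCH2CH2Cl (2 mM in 13), 60 °C
Reagents that add atoms: none
Why: PhI(OAc)2 exchanges an acetate for the oxime oxygen and the adduct collapses to iodobenzene, acetic acid and nitrile oxide 14, whose C≡N–O unit adds in a concerted thermal [3+2] manner across the tethered C3≡C4 bond, forming C2–C3 and O–C4 in one event; the closest known reaction type is the intramolecular nitrile oxide–alkyne cycloaddition used for benzo-fused isoxazoles. The isoxazole closes by the cycloaddition itself (C2, N and O of the dipole with C3 and C4 of the alkyne), and the oxocine closes in the fused mode, the new C2–C3 bond completing the eight-membered ring C2–C1'–C2'–O–C11–C10–C9–C3, whose tether is restricted by the aryl C1'–C2' edge and by the geminal methyl groups at C11 (Thorpe–Ingold effect). No stereocentre is created. The step needs regioselectivity and it needs ring closure to outrun dimerisation of the dipole to the furoxan: the O–C11–C10–C9 tether lets the nitrile oxide carbon reach only the proximal alkyne carbon C3 (the reverse orientation would require an impossibly strained bridged bicycle), slow generation of 14 at high dilution keeps its standing concentration low, and the ortho tertiary alkoxy group shields the dipole carbon against bimolecular attack. A trivalent iodine oxidant is chosen over hypochlorite or N-chlorosuccinimide because it should not halogenate the two electron-rich arenes, and the aromaticity gained in the isoxazole makes the addition irreversible.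

**Step 9**
Reactants: 15 isoxazole-fused benzoxocine
Product: 16 (Z)-enaminone: eight-membered ring with the C2(NH2)=C3 double bond, C2 on ring B (4'-OH free), C3 bearing the 4-methoxy-2,6-bis(methoxymethoxy)benzoyl group
Conditions: H2 (1 atm), 10% Pd/C, EtOH/EtOAc 1:1, rt
Reagents that add atoms: none
Why: Catalytic hydrogenolysis should cleave the weak isoxazole N–O bond to the hydrogen-bonded vinylogous amide, which resists further reduction, and remove the benzyl ether in the same operation; the Z geometry follows from the ring and from the cis relation of N and O in the isoxazole, and the acetals and the tertiary aryl ether are inert.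

**Step 10**
Reactants: 16 (Z)-enaminone
Product: 18 cyclointegrin, via bisphenol enaminone 17 (not isolated)
Conditions: HCl (1 M), MeOH, 40 °C
Reagents that add atoms: none
Why: Acid-catalysed transacetalisation to methanol should remove both methoxymethyl groups (each activated by the ortho carbonyl), after which either of the two equivalent phenols adds to C2 of the N-protonated enaminone in a 6-exo-trig addition–elimination that expels ammonia and gives the pyranone (enaminone-to-chromone cyclocondensation), the other phenol becoming the hydrogen-bonded 5-OH, while dilute methanolic HCl at 40 °C should be too mild to ionise the tertiary aryl ether at a competing rate.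

**Compound list**
1 | 5-methoxyresorcinol | COc1cc(O)cc(O)c1 | starting material
2 | 1-methoxy-3,5-bis(methoxymethoxy)benzene | COCOc1cc(OC)cc(OCOC)c1 | intermediate
3 | [4-methoxy-2,6-bis(methoxymethoxy)phenyl]lithium | [Li]c1c(OCOC)cc(OC)cc1OCOC | intermediate
4 | 2-iodo-5-methoxy-1,3-bis(methoxymethoxy)benzene | COCOc1cc(OC)cc(OCOC)c1I | intermediate
5 | ethyl pent-4-ynoate | C#CCCC(=O)OCC | starting material
6 | 2-methylhex-5-yn-2-ol | C#CCCC(C)(C)O | intermediate
7 | 6-[4-methoxy-2,6-bis(methoxymethoxy)phenyl]-2-methylhex-5-yn-2-ol | COCOc1cc(OC)cc(OCOC)c1C#CCCC(C)(C)O | intermediate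
8 | 4-(benzyloxy)-2-fluorobenzonitrile | N#Cc1ccc(OCc2ccccc2)cc1F | starting material
9 | potassium 6-[4-methoxy-2,6-bis(methoxymethoxy)phenyl]-2-methylhex-5-yn-2-olate | COCOc1cc(OC)cc(OCOC)c1C#CCCC(C)(C)[O-].[K+] | intermediate
10 | 4-(benzyloxy)-2-{[6-(4-methoxy-2,6-bis(methoxymethoxy)phenyl)-2-methylhex-5-yn-2-yl]oxy}benzonitrile | N#Cc1ccc(OCc2ccccc2)cc1OC(C)(C)CCC#Cc1c(OCOC)cc(OC)cc1OCOC | intermediate
11 | N-(diisobutylaluminio) aldimine of 12 | CC(C)C[Al](CC(C)C)N=Cc1ccc(OCc2ccccc2)cc1OC(C)(C)CCC#Cc1c(OCOC)cc(OC)cc1OCOC | intermediate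
12 | 4-(benzyloxy)-2-{[6-(4-methoxy-2,6-bis(methoxymethoxy)phenyl)-2-methylhex-5-yn-2-yl]oxy}benzaldehyde | O=Cc1ccc(OCc2ccccc2)cc1OC(C)(C)CCC#Cc1c(OCOC)cc(OC)cc1OCOC | intermediate
13 | (E)-4-(benzyloxy)-2-{[6-(4-methoxy-2,6-bis(methoxymethoxy)phenyl)-2-methylhex-5-yn-2-yl]oxy}benzaldehyde oxime | O/N=C/c1ccc(OCc2ccccc2)cc1OC(C)(C)CCC#Cc1c(OCOC)cc(OC)cc1OCOC | intermediate
14 | nitrile oxide of 13 | [O-][N+]#Cc1ccc(OCc2ccccc2)cc1OC(C)(C)CCC#Cc1c(OCOC)cc(OC)cc1OCOC | intermediate
15 | isoxazole-fused benzoxocine (5-aryl isoxazole, C3 on ring B, C4 tethered to C2'–O; 4'-OBn, two OCH2OCH3 on ring A) | COc1cc(OCOC)c(-c2onc3c2CCC(C)(C)Oc2cc(OCc4ccccc4)ccc2-3)c(OCOC)c1 | intermediate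
16 | (Z)-enaminone (C2–NH2, C3–aroyl, 4'-OH free, two OCH2OCH3 on ring A) | N/C1=C(\C(=O)c2c(OCOC)cc(OC)cc2OCOC)CCC(C)(C)Oc2cc(O)ccc21 | intermediate
17 | (Z)-enaminone with free 2,6-dihydroxy-4-methoxybenzoyl group | N/C1=C(\C(=O)c2c(O)cc(OC)cc2O)CCC(C)(C)Oc2cc(O)ccc21 | intermediate
18 | cyclointegrin | COc1cc(O)c2c(=O)c3c(oc2c1)-c1ccc(O)cc1OC(C)(C)CC3 | target

**Totals**
Total steps: 10. Longest linear sequence: 9 steps (steps 1, 2, 4, 5, 6, 7, 8, 9, 10, from 1 to 18).

**Steps most likely to fail**

Step 8. The slow eight-membered ring closure may be outrun by bimolecular dimerisation of the nitrile oxide to the furoxan or by capture of the dipole by acetic acid, and the iodane may oxidise the trialkoxyarene. The fallback changes the dipolarophile and sets out from 13. Semi-hydrogenation of the alkyne (H2, Pd/CaCO3 poisoned with Pb(OAc)2, quinoline, EtOAc, rt) should give the (E)-oxime of the (Z)-alkene F1. Oxidation under the conditions of step 8 should give the nitrile oxide F2, which closes by intramolecular nitrile oxide–alkene cycloaddition to the racemic cis-isoxazoline F3. The bent cis-styrene holds C3 closer to the dipole than the linear alkyne does, and the forming ring contains two sp3 carbons. Dehydrogenation with DDQ (PhMe, 80 °C; activated MnO2 as alternative) erases both stereocentres and returns the route at 15.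

Step 10. Protonation and ionisation of the tertiary aryl ether may open the oxocine, followed by elimination or capture by methanol, in competition with acetal cleavage and ring closure. The fallback moves the unmasking of ring A into the hydrogenolysis, so that no mineral acid meets the tertiary ether; it sets out from 4 and returns at 17.
- HCl/MeOH removes both acetals of 4 to give 2-iodo-5-methoxybenzene-1,3-diol F4.
- BnBr, K2CO3, DMF gives 1,3-bis(benzyloxy)-2-iodo-5-methoxybenzene F5.
- Sonogashira coupling with 6 as in step 4 gives the bis(benzyloxy) alkynol F6.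
- Its potassium alkoxide F7 (KN(SiMe3)2, THF) displaces fluoride from 8 to give the nitrile F8.
- i-Bu2AlH gives the N-aluminio aldimine F9, hydrolysed to the aldehyde F10.
- NH2OH·HCl, NaOAc gives the (E)-oxime F11.
- PhI(OAc)2 under the conditions of step 8 gives the nitrile oxide F12, which cyclises to the tribenzyl isoxazole F13.
- H2, 10% Pd/C cleaves the three benzyl ethers and the N–O bond to give 17, which is closed to 18 in AcOH at 60 °C.

Step 9. N–O hydrogenolysis of the fully substituted, doubly flanked isoxazole may stall as the liberated amine poisons the catalyst, or the enaminone C=C may be over-reduced. The fallback separates N–O cleavage from debenzylation and reorders the endgame; it sets out from 15. Mo(CO)6 in MeCN/H2O at 80 °C should cleave the N–O bond reductively to the 4'-O-benzyl enaminone F14. HCl (1 M) in MeOH at 40 °C removes the acetals to give the bisphenol F15 (not isolated), which closes to 4'-O-benzylcyclointegrin F16. Hydrogenolysis of the benzyl ether on the robust flavone (H2, 10% Pd/C, EtOAc) returns the route at 18.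

**Further compounds**
F1 | step 8 | (E)-oxime of (Z)-4-(benzyloxy)-2-{[6-(4-methoxy-2,6-bis(methoxymethoxy)phenyl)-2-methylhex-5-en-2-yl]oxy}benzaldehyde | O/N=C/c1ccc(OCc2ccccc2)cc1OC(C)(C)CC/C=C\c1c(OCOC)cc(OC)cc1OCOC
F2 | step 8 | nitrile oxide of F1 | [O-][N+]#Cc1ccc(OCc2ccccc2)cc1OC(C)(C)CC/C=C\c1c(OCOC)cc(OC)cc1OCOC
F3 | step 8 | cis-4,5-dihydro analogue of 15 (isoxazoline, racemic, one enantiomer drawn) | COc1cc(OCOC)c([C@H]2ON=C3[C@H]2CCC(C)(C)Oc2cc(OCc4ccccc4)ccc2-3)c(OCOC)c1
F4 | step 10 | 2-iodo-5-methoxybenzene-1,3-diol | COc1cc(O)c(I)c(O)c1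
F5 | step 10 | 1,3-bis(benzyloxy)-2-iodo-5-methoxybenzene | COc1cc(OCc2ccccc2)c(I)c(OCc2ccccc2)c1
F6 | step 10 | 6-[2,6-bis(benzyloxy)-4-methoxyphenyl]-2-methylhex-5-yn-2-ol | COc1cc(OCc2ccccc2)c(C#CCCC(C)(C)O)c(OCc2ccccc2)c1
F7 | step 10 | potassium alkoxide of F6 | COc1cc(OCc2ccccc2)c(C#CCCC(C)(C)[O-])c(OCc2ccccc2)c1.[K+]
F8 | step 10 | 4-(benzyloxy)-2-{[6-(2,6-bis(benzyloxy)-4-methoxyphenyl)-2-methylhex-5-yn-2-yl]oxy}benzonitrile | N#Cc1ccc(OCc2ccccc2)cc1OC(C)(C)CCC#Cc1c(OCc2ccccc2)cc(OC)cc1OCc1ccccc1
F9 | step 10 | N-(diisobutylaluminio) aldimine of F10 | CC(C)C[Al](CC(C)C)N=Cc1ccc(OCc2ccccc2)cc1OC(C)(C)CCC#Cc1c(OCc2ccccc2)cc(OC)cc1OCc1ccccc1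
F10 | step 10 | 4-(benzyloxy)-2-{[6-(2,6-bis(benzyloxy)-4-methoxyphenyl)-2-methylhex-5-yn-2-yl]oxy}benzaldehyde | O=Cc1ccc(OCc2ccccc2)cc1OC(C)(C)CCC#Cc1c(OCc2ccccc2)cc(OC)cc1OCc1ccccc1
F11 | step 10 | (E)-oxime of F10 | O/N=C/c1ccc(OCc2ccccc2)cc1OC(C)(C)CCC#Cc1c(OCc2ccccc2)cc(OC)cc1OCc1ccccc1
F12 | step 10 | nitrile oxide of F11 | [O-][N+]#Cc1ccc(OCc2ccccc2)cc1OC(C)(C)CCC#Cc1c(OCc2ccccc2)cc(OC)cc1OCc1ccccc1
F13 | step 10 | tribenzyl analogue of 15 (ring A 2,6-bis(benzyloxy)-4-methoxy) | COc1cc(OCc2ccccc2)c(-c2onc3c2CCC(C)(C)Oc2cc(OCc4ccccc4)ccc2-3)c(OCc2ccccc2)c1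
F14 | step 9 | 4'-O-benzyl ether of enaminone 16 | N/C1=C(\C(=O)c2c(OCOC)cc(OC)cc2OCOC)CCC(C)(C)Oc2cc(OCc3ccccc3)ccc21
F15 | step 9 | 4'-O-benzyl ether of enaminone 17 | N/C1=C(\C(=O)c2c(O)cc(OC)cc2O)CCC(C)(C)Oc2cc(OCc3ccccc3)ccc21
F16 | step 9 | 4'-O-benzylcyclointegrin | COc1cc(O)c2c(=O)c3c(oc2c1)-c1ccc(OCc4ccccc4)cc1OC(C)(C)CC3
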